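**Retrosynthetic overview**

- The target comes from its 4-hydroxy-3,5-dimethoxyphenyl analogue by a final phenol O-methylation.
- The oxolane is the only ring and is formed second to last: the benzylic CH2 of a seco-lignan triol is dehydrogenated to a para-quinone methide, which the primary hydroxyl captures 5-exo (C2–O bond, sets C2).
- The triol comes from a 2,3-dibenzylsuccinyl bis-imide by hydride reduction, which removes both auxiliaries and the phenol ester together.
- The C3–C4 bond (lignan 8–8' bond) comes from a crossed oxidative coupling of two 3-arylpropanoyl imide enolates carrying the same (R)-oxazolidinone (sets C3 and C4).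
- The imides come from 3-(3,4-dimethoxyphenyl)propanoic acid, sinapic acid and (R)-4-benzyl-1,3-oxazolidin-2-one.

Assumption: the SMILES is read as the (2R,3S,4S)-oxolane (2,3-trans, 3,4-cis; lignan numbering 7R,8S,8'S), and the three starting materials above are taken as cheap catalogue chemicals.

**Route**

Step 1
Reactants: 1 3-(3,4-dimethoxyphenyl)propanoic acid; 2 (R)-4-benzyl-1,3-oxazolidin-2-one
Product: 4 (R)-4-benzyl-3-[3-(3,4-dimethoxyphenyl)propanoyl]-1,3-oxazolidin-2-one, via mixed pivalic anhydride 3 (not isolated)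
Conditions: PivCl, Et3N, THF, −20 °C; then LiCl, 2, −20 °C → rt
Reagents that add atoms: none
Why: N-acylation of the oxazolidinone through the mixed pivalic anhydride, which is attacked at its less hindered carbonyl; no stereocentre is formed.

Step 2
Reactants: 5 sinapic acid, (E)-3-(4-hydroxy-3,5-dimethoxyphenyl)prop-2-enoic acid
Product: 6 3-(4-hydroxy-3,5-dimethoxyphenyl)propanoic acid
Conditions: H2 (1 atm), 10% Pd/C, MeOH, rt
Reagents that add atoms: none
Why: Heterogeneous catalytic hydrogenation of the cinnamic C=C bond; the arene and the acid are untouched.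

Step 3
Reactants: 6 3-(4-hydroxy-3,5-dimethoxyphenyl)propanoic acid; 2 (R)-4-benzyl-1,3-oxazolidin-2-one
Product: 8 (R)-4-benzyl-3-{3-[3,5-dimethoxy-4-(pivaloyloxy)phenyl]propanoyl}-1,3-oxazolidin-2-one, via aryl pivalate mixed anhydride 7 (not isolated)
Conditions: PivCl (2.2 equiv), Et3N (3.5 equiv), DMAP (cat.), THF, 0 °C; then LiCl, 2, rt
Reagents that add atoms: pivaloyl chloride, CC(C)(C)C(=O)Cl
Why: The acid chloride caps both the carboxylate (mixed anhydride) and the phenol (DMAP-catalysed esterification) faster than the anhydride can acylate a phenol, and the auxiliary then attacks only the unhindered acyl carbon (mixed-anhydride N-acylation), so the phenol is protected as a pivalate at no extra step.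

Step 4
Reactants: 4 (R)-4-benzyl-3-[3-(3,4-dimethoxyphenyl)propanoyl]-1,3-oxazolidin-2-one; 8 (R)-4-benzyl-3-{3-[3,5-dimethoxy-4-(pivaloyloxy)phenyl]propanoyl}-1,3-oxazolidin-2-one
Product: 11 (R)-4-benzyl-3-{(2S,3S)-4-[(R)-4-benzyl-2-oxo-1,3-oxazolidin-3-yl]-2-(3,4-dimethoxybenzyl)-3-[3,5-dimethoxy-4-(pivaloyloxy)benzyl]-4-oxobutanoyl}-1,3-oxazolidin-2-one, via veratryl imide lithium enolate 9 (not isolated), via syringyl imide lithium enolate 10 (not isolated)
Conditions: 4 (3 equiv), 8 (1 equiv), LiN(iPr)2 (4.2 equiv), THF, −78 °C; then anhydrous CuCl2 (4.4 equiv) in DMF, −78 °C → rt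
Reagents that add atoms: none
Why: One-electron oxidation of the two chelated Z-lithium enolates by CuCl2 joins their alpha-carbons (oxidative enolate coupling, the laboratory counterpart of the 8–8' phenylpropanoid coupling), each enolate reacting on the face away from its 4-benzyl group so that both (R)-auxiliaries induce S; the threefold excess of cheap 4 sends statistically about three quarters of the coupling of 8 into the crossed product, which the pivalate makes chromatographically distinct from the symmetrical dimers.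

Step 5
Reactants: 11 the crossed (2S,3S)-succinyl bis-imide
Product: 12 (2S,3S)-2-(3,4-dimethoxybenzyl)-3-(4-hydroxy-3,5-dimethoxybenzyl)butane-1,4-diol
Conditions: LiAlH4 (4 equiv), THF, 0 °C → rt; aqueous Rochelle salt work-up
Reagents that add atoms: none
Why: Hydride reduction of both exocyclic imide carbonyls to primary alcohols and reductive cleavage of the aryl pivalate in one operation; the two stereocentres are not enolisable under these conditions and are retained.

Step 6
Reactants: 12 (2S,3S)-2-(3,4-dimethoxybenzyl)-3-(4-hydroxy-3,5-dimethoxybenzyl)butane-1,4-diol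
Product: 14 4-[(2R,3S,4S)-4-(3,4-dimethoxybenzyl)-3-(hydroxymethyl)oxolan-2-yl]-2,6-dimethoxyphenol, via para-quinone methide 13 (not isolated)
Conditions: DDQ (1.0 equiv, slow addition), CH2Cl2/1,4-dioxane, 0 °C → rt, 30 min
Reagents that add atoms: none
Why: DDQ dehydrogenates the para-alkyl syringol far faster than the fully methylated veratryl ring, and the resulting para-quinone methide is captured 5-exo by the C1 hydroxyl (intramolecular oxa-1,6-conjugate addition, an oxidative cycloetherification that mirrors the quinone-methide closure of lignan biosynthesis; the other hydroxyl could only give an oxetane), the reversible closure placing the aryl group trans to the adjacent hydroxymethyl group to give the 2R, 2,3-trans-3,4-cis ring.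

Step 7
Reactants: 14 4-[(2R,3S,4S)-4-(3,4-dimethoxybenzyl)-3-(hydroxymethyl)oxolan-2-yl]-2,6-dimethoxyphenol
Product: 15 [(2R,3S,4S)-4-(3,4-dimethoxybenzyl)-2-(3,4,5-trimethoxyphenyl)oxolan-3-yl]methanol
Conditions: MeI, K2CO3, acetone, 50 °C
Reagents that add atoms: iodomethane, CI
Why: Williamson O-methylation of the phenoxide only, since carbonate does not deprotonate the primary alcohol; methylation also removes the phenol needed for quinone-methide reopening, so C2 is fixed.

**Compound list**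

1 | 3-(3,4-dimethoxyphenyl)propanoic acid | COc1ccc(CCC(=O)O)cc1OC | starting material
2 | (R)-4-benzyl-1,3-oxazolidin-2-one | O=C1N[C@H](Cc2ccccc2)CO1 | starting material
3 | 3-(3,4-dimethoxyphenyl)propanoic pivalic anhydride | COc1ccc(CCC(=O)OC(=O)C(C)(C)C)cc1OC | intermediate
4 | (R)-4-benzyl-3-[3-(3,4-dimethoxyphenyl)propanoyl]-1,3-oxazolidin-2-one | COc1ccc(CCC(=O)N2[C@H](Cc3ccccc3)COC2=O)cc1OC | intermediate
5 | sinapic acid, (E)-3-(4-hydroxy-3,5-dimethoxyphenyl)prop-2-enoic acid | COc1cc(/C=C/C(=O)O)cc(OC)c1O | starting material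
6 | 3-(4-hydroxy-3,5-dimethoxyphenyl)propanoic acid | COc1cc(CCC(=O)O)cc(OC)c1O | intermediate
7 | 3-[3,5-dimethoxy-4-(pivaloyloxy)phenyl]propanoic pivalic anhydride | COc1cc(CCC(=O)OC(=O)C(C)(C)C)cc(OC)c1OC(=O)C(C)(C)C | intermediate
8 | (R)-4-benzyl-3-{3-[3,5-dimethoxy-4-(pivaloyloxy)phenyl]propanoyl}-1,3-oxazolidin-2-one | COc1cc(CCC(=O)N2[C@H](Cc3ccccc3)COC2=O)cc(OC)c1OC(=O)C(C)(C)C | intermediate
9 | lithium (Z)-enolate of 4 | COc1ccc(C/C=C(\[O-])N2[C@H](Cc3ccccc3)COC2=O)cc1OC.[Li+] | intermediate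
10 | lithium (Z)-enolate of 8 | COc1cc(C/C=C(\[O-])N2[C@H](Cc3ccccc3)COC2=O)cc(OC)c1OC(=O)C(C)(C)C.[Li+] | intermediate
11 | (R)-4-benzyl-3-{(2S,3S)-4-[(R)-4-benzyl-2-oxo-1,3-oxazolidin-3-yl]-2-(3,4-dimethoxybenzyl)-3-[3,5-dimethoxy-4-(pivaloyloxy)benzyl]-4-oxobutanoyl}-1,3-oxazolidin-2-one | COc1ccc(C[C@H](C(=O)N2[C@H](Cc3ccccc3)COC2=O)[C@H](Cc4cc(OC)c(OC(=O)C(C)(C)C)c(OC)c4)C(=O)N5[C@H](Cc6ccccc6)COC5=O)cc1OC | intermediate
12 | (2S,3S)-2-(3,4-dimethoxybenzyl)-3-(4-hydroxy-3,5-dimethoxybenzyl)butane-1,4-diol | COc1ccc(C[C@H](CO)[C@H](Cc2cc(OC)c(O)c(OC)c2)CO)cc1OC | intermediate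
13 | 4-[(2S,3S)-3-(3,4-dimethoxybenzyl)-4-hydroxy-2-(hydroxymethyl)butylidene]-2,6-dimethoxycyclohexa-2,5-dien-1-one | COc1ccc(C[C@H](CO)[C@H](C=C2C=C(OC)C(=O)C(OC)=C2)CO)cc1OC | intermediate
14 | 4-[(2R,3S,4S)-4-(3,4-dimethoxybenzyl)-3-(hydroxymethyl)oxolan-2-yl]-2,6-dimethoxyphenol | COc1ccc(C[C@@H]2CO[C@@H](c3cc(OC)c(O)c(OC)c3)[C@@H]2CO)cc1OC | intermediate
15 | [(2R,3S,4S)-4-(3,4-dimethoxybenzyl)-2-(3,4,5-trimethoxyphenyl)oxolan-3-yl]methanol | COc1ccc(C[C@@H]2CO[C@@H](c3cc(OC)c(OC)c(OC)c3)[C@@H]2CO)cc1OC | target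

**Step count**

Total steps: 7. Longest linear sequence: 6 (5 → 6 → 8 → 11 → 12 → 14 → 15).

**Steps most likely to fail, with fallbacks**

Step 4 (crossed oxidative coupling). The risks are a poor crossed-to-symmetrical ratio, a difficult separation, and eroded diastereoselectivity under copper oxidation. The fallback replaces the statistical bis-imide coupling with a hetero-selective imide/ester enolate coupling followed by lactone equilibration; it sets out from 1 and 8 and returns to the route at 12.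
- Acid 1 is esterified (Boc2O, DMAP, t-BuOH) to tert-butyl 3-(3,4-dimethoxyphenyl)propanoate F1.
- The mixed lithium enolates of 8 and F1 (LiN(iPr)2, THF, −78 °C) are oxidised with Fe(acac)3 to tert-butyl (3S)-4-[(R)-4-benzyl-2-oxo-1,3-oxazolidin-3-yl]-2-(3,4-dimethoxybenzyl)-3-[3,5-dimethoxy-4-(pivaloyloxy)benzyl]-4-oxobutanoate F2. The auxiliary fixes the syringyl-bearing carbon; the ester alpha-carbon is an epimer mixture.
- LiBH4 (THF, 1 equiv H2O, 0 °C) cleaves only the imide to give tert-butyl (3S)-2-(3,4-dimethoxybenzyl)-3-[3,5-dimethoxy-4-(pivaloyloxy)benzyl]-4-hydroxybutanoate F3.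
- TsOH in warm toluene closes the lactone, and DBU equilibrates its alpha-carbon to the trans isomer (3S,4S)-3-(3,4-dimethoxybenzyl)-4-[3,5-dimethoxy-4-(pivaloyloxy)benzyl]oxolan-2-one F4.
- LiAlH4 opens the lactone and removes the pivalate to give 12.

Step 6 (oxidative quinone-methide cyclisation). The risks are over-oxidation of the product phenol, Friedel–Crafts closure by the veratryl ring to an aryltetralin, and incomplete 2,3-trans control. The fallback separates the oxidation from the ring closure; it sets out from 12 and returns at 14.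
- DDQ in CH2Cl2/MeOH at 0 °C lets the solvent trap the quinone methide, giving the benzylic methyl ether (2S,3S)-2-(3,4-dimethoxybenzyl)-3-[(4-hydroxy-3,5-dimethoxyphenyl)(methoxy)methyl]butane-1,4-diol F5 as an epimer mixture.
- Catalytic BF3·OEt2 in CH2Cl2 at −40 °C ionises this ether and closes the oxolane under thermodynamic control to 14.

Step 3 (one-pot pivaloylation and N-acylation). The risk is that the mixed anhydride acylates a phenol before pivaloyl chloride does, giving oligomeric aryl esters. The fallback protects first and then acylates through the acid chloride; it sets out from 6 and returns at 8.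
- PivCl in aqueous NaOH (Schotten–Baumann) gives 3-[3,5-dimethoxy-4-(pivaloyloxy)phenyl]propanoic acid F6.
- (COCl)2 with catalytic DMF in CH2Cl2 gives 3-[3,5-dimethoxy-4-(pivaloyloxy)phenyl]propanoyl chloride F7.
- F7 is added to the N-lithio derivative of 2 (n-BuLi, THF, −78 °C) to give 8.

**Further compounds**

F1 | step 4 | tert-butyl 3-(3,4-dimethoxyphenyl)propanoate | CC(C)(C)OC(=O)CCc1ccc(OC)c(OC)c1
F2 | step 4 | tert-butyl (3S)-4-[(R)-4-benzyl-2-oxo-1,3-oxazolidin-3-yl]-2-(3,4-dimethoxybenzyl)-3-[3,5-dimethoxy-4-(pivaloyloxy)benzyl]-4-oxobutanoate, epimers at C2 | CC(C)(C)OC(=O)C(Cc1ccc(OC)c(OC)c1)[C@H](Cc1cc(OC)c(OC(=O)C(C)(C)C)c(OC)c1)C(=O)N1[C@H](Cc2ccccc2)COC1=O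
F3 | step 4 | tert-butyl (3S)-2-(3,4-dimethoxybenzyl)-3-[3,5-dimethoxy-4-(pivaloyloxy)benzyl]-4-hydroxybutanoate, epimers at C2 | CC(C)(C)OC(=O)C(Cc1ccc(OC)c(OC)c1)[C@H](Cc1cc(OC)c(OC(=O)C(C)(C)C)c(OC)c1)CO
F4 | step 4 | (3S,4S)-3-(3,4-dimethoxybenzyl)-4-[3,5-dimethoxy-4-(pivaloyloxy)benzyl]oxolan-2-one | COc1ccc(C[C@@H]2C(=O)OC[C@H]2Cc3cc(OC)c(OC(=O)C(C)(C)C)c(OC)c3)cc1OC
F5 | step 6 | (2S,3S)-2-(3,4-dimethoxybenzyl)-3-[(4-hydroxy-3,5-dimethoxyphenyl)(methoxy)methyl]butane-1,4-diol, epimers at the benzylic carbon | COc1ccc(C[C@H](CO)[C@H](C(OC)c2cc(OC)c(O)c(OC)c2)CO)cc1OC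
F6 | step 3 | 3-[3,5-dimethoxy-4-(pivaloyloxy)phenyl]propanoic acid | COc1cc(CCC(=O)O)cc(OC)c1OC(=O)C(C)(C)C
F7 | step 3 | 3-[3,5-dimethoxy-4-(pivaloyloxy)phenyl]propanoyl chloride | COc1cc(CCC(=O)Cl)cc(OC)c1OC(=O)C(C)(C)C
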